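The diaryl ether is disconnected at the O–C1' bond, with ring B carried as a cyclohexane-1,3-dione and aromatised late. Ring B bears hydroxyl (C6'), the ether oxygen (C1') and bromine (C2') on consecutive carbons and a second bromine on C5'. These four carbons map onto C1 (C=O), C2, C3 (C=O) and C6 of a 2-oxygenated cyclohexane-1,3-dione. In one operation a rhodium carbenoid from 2-diazocyclohexane-1,3-dione inserts into the O–H bond of 3,5-dibromo-2-methoxyphenol (ring A, C1 oxygen masked as methyl ether). The crowded ether thus forms at a carbene carbon and no C–Br bond is put at risk. The precursors are a symmetric diazodione and a monoprotected dibromocatechol.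

Key step: step 4

Remark: dione 7 is written as the diketone but should exist largely as its enol, 2-aryloxy-3-hydroxycyclohex-2-en-1-one, the form that reacts in step 5; the target has no stereocentre.

Step 1
Reactants: 1 cyclohexane-1,3-dione
Product: 2 2-diazocyclohexane-1,3-dione
Conditions: p-ABSA, Et3N, MeCN, 0 °C → rt
Reagents that add atoms: 4-acetamidobenzenesulfonyl azide (p-ABSA), CC(=O)Nc1ccc(cc1)S(=O)(=O)N=[N+]=[N-]
Why: Regitz diazo transfer, in which the enolate of the acidic 1,3-dione attacks the terminal azide nitrogen and the adduct fragments to the 2-diazo-1,3-dione and the sulfonamide.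

Step 2
Reactants: 3 3,5-dibromo-2-hydroxybenzaldehyde
Product: 4 3,5-dibromo-2-methoxybenzaldehyde
Conditions: MeI, K2CO3, DMF, rt
Reagents that add atoms: iodomethane, CI
Why: Williamson ether synthesis, the acidic phenoxide (formyl and bromine ortho, bromine para) being methylated by SN2 attack on MeI while the aldehyde is inert to carbonate.

Step 3
Reactants: 4 3,5-dibromo-2-methoxybenzaldehyde
Product: 6 3,5-dibromo-2-methoxyphenol, via aryl formate 5 (not isolated)
Conditions: mCPBA, CH2Cl2, 40 °C; then Et3N (cat.), MeOH, rt
Reagents that add atoms: 3-chloroperoxybenzoic acid (mCPBA), OOC(=O)c1cccc(Cl)c1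
Why: Baeyer–Villiger (Dakin-type) oxidation, in which the aryl group of the Criegee adduct, helped by its ortho methoxy donor, migrates to oxygen to give formate 5, whose labile ester is then cleaved by methanolysis without touching the methyl ether or the bromines.

Step 4
Reactants: 2 2-diazocyclohexane-1,3-dione; 6 3,5-dibromo-2-methoxyphenol
Product: 7 2-(3,5-dibromo-2-methoxyphenoxy)cyclohexane-1,3-dione
Conditions: Rh2(OAc)4 (2 mol %), PhF, 80 °C, slow addition of 2 to 6 (1.3 equiv)
Reagents that add atoms: none
Why: Rh2(OAc)4 (dirhodium tetraacetate, divalent rhodium) expels N2 from 2 to form an electrophilic acceptor/acceptor rhodium carbenoid; the hydroxyl oxygen of 6 attacks the carbene carbon to give an oxonium ylide, and proton transfer from oxygen to carbon releases 7 and the catalyst. The closest known reaction type is the Rh2(OAc)4-catalysed O–H insertion of cyclic 2-diazo-1,3-diones into alcohols and phenols. No ring is closed and no stereocentre is created; the single new bond is O–C1' (C2 of the dione). The step needs chemoselectivity for O–H insertion over cyclopropanation (Buchner reaction) or C–H insertion on ring A and over attack by the methoxy oxygen; the hydroxyl lone pair is the best donor, ring A is deactivated by its two bromines, and the catalyst does not insert into C–Br bonds. Fluorobenzene is a poorly reactive solvent toward the carbenoid, and slow addition of 2 to a slight excess of 6 keeps the carbenoid concentration low so that the enol O–H of 7 does not compete.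

Step 5
Reactants: 7 2-(3,5-dibromo-2-methoxyphenoxy)cyclohexane-1,3-dione
Product: 8 3-bromo-2-(3,5-dibromo-2-methoxyphenoxy)cyclohex-2-en-1-one
Conditions: Ph3PBr2, Et3N, CH2Cl2, 0 °C → rt
Reagents that add atoms: dibromotriphenylphosphorane, BrP(Br)(c1ccccc1)(c1ccccc1)c1ccccc1
Why: Deoxybromination of a cyclic 1,3-dione, in which the enol oxygen of 7 is activated as an oxyphosphonium ion and bromide replaces it by addition–elimination at the β-carbon with loss of Ph3P=O; since 7 is symmetric, only one 3-bromoenone can form.

Step 6
Reactants: 8 3-bromo-2-(3,5-dibromo-2-methoxyphenoxy)cyclohex-2-en-1-one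
Product: 10 3,6,6-tribromo-2-(3,5-dibromo-2-methoxyphenoxy)cyclohex-2-en-1-one, via monobromo enone 9 (not isolated)
Conditions: LiN(SiMe3)2, THF, −78 °C; NBS; then LiN(SiMe3)2; NBS, −78 → −40 °C; aq. NH4Cl
Reagents that add atoms: N-bromosuccinimide, O=C1CCC(=O)N1Br
Why: Kinetic enolate α-halogenation, in which the hindered non-nucleophilic base removes a C6 (α') proton to give the cross-conjugated enolate that NBS brominates to 9, and the more acidic 9 is brominated at the same carbon in the second cycle; LiN(SiMe3)2 is too weak to metalate the ring A C–H between the two bromines, and C4 is not touched under kinetic control.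

Step 7
Reactants: 10 3,6,6-tribromo-2-(3,5-dibromo-2-methoxyphenoxy)cyclohex-2-en-1-one
Product: 12 3,6-dibromo-2-(3,5-dibromo-2-methoxyphenoxy)phenol, via dienone tautomer 11 (not isolated)
Conditions: Li2CO3, LiBr, DMF, 90 °C
Reagents that add atoms: none
Why: Classical Li2CO3/LiBr dehydrobromination of an α-bromo ketone (loss of a C5 hydrogen and one C6 bromine) gives cross-conjugated dienone 11, whose tautomerisation to the phenol is driven by aromatisation, while the vinylic and aryl bromides meet no nucleophile other than bromide.

Step 8
Reactants: 12 3,6-dibromo-2-(3,5-dibromo-2-methoxyphenoxy)phenol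
Product: 13 3,6-dibromo-2-(3,5-dibromo-2-hydroxyphenoxy)phenol
Conditions: BBr3, CH2Cl2, −78 °C → rt; H2O
Reagents that add atoms: none
Why: Lewis acid-mediated aryl methyl ether cleavage, in which BBr3 coordinates the methoxy oxygen and bromide removes the methyl group by SN2 attack, the diaryl ether and all C–Br bonds being inert and hydrolytic work-up freeing both phenols.

Compound list
1 | cyclohexane-1,3-dione | O=C1CCCC(=O)C1 | starting material
2 | 2-diazocyclohexane-1,3-dione | [N-]=[N+]=C1C(=O)CCCC1=O | intermediate
3 | 3,5-dibromo-2-hydroxybenzaldehyde (3,5-dibromosalicylaldehyde) | O=Cc1cc(Br)cc(Br)c1O | starting material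
4 | 3,5-dibromo-2-methoxybenzaldehyde | COc1c(Br)cc(Br)cc1C=O | intermediate
5 | 3,5-dibromo-2-methoxyphenyl formate | COc1c(Br)cc(Br)cc1OC=O | intermediate (not isolated)
6 | 3,5-dibromo-2-methoxyphenol | COc1c(Br)cc(Br)cc1O | intermediate
7 | 2-(3,5-dibromo-2-methoxyphenoxy)cyclohexane-1,3-dione | COc1c(Br)cc(Br)cc1OC1C(=O)CCCC1=O | intermediate
8 | 3-bromo-2-(3,5-dibromo-2-methoxyphenoxy)cyclohex-2-en-1-one | COc1c(Br)cc(Br)cc1OC1=C(Br)CCCC1=O | intermediate
9 | 3,6-dibromo-2-(3,5-dibromo-2-methoxyphenoxy)cyclohex-2-en-1-one, racemic at C6 | COc1c(Br)cc(Br)cc1OC1=C(Br)CCC(Br)C1=O | intermediate (not isolated)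
10 | 3,6,6-tribromo-2-(3,5-dibromo-2-methoxyphenoxy)cyclohex-2-en-1-one | COc1c(Br)cc(Br)cc1OC1=C(Br)CCC(Br)(Br)C1=O | intermediate
11 | 3,6-dibromo-2-(3,5-dibromo-2-methoxyphenoxy)cyclohexa-2,5-dien-1-one | COc1c(Br)cc(Br)cc1OC1=C(Br)CC=C(Br)C1=O | intermediate (not isolated)
12 | 3,6-dibromo-2-(3,5-dibromo-2-methoxyphenoxy)phenol | COc1c(Br)cc(Br)cc1Oc1c(Br)ccc(Br)c1O | intermediate
13 | 3,6-dibromo-2-(3,5-dibromo-2-hydroxyphenoxy)phenol | Oc1c(Br)cc(Br)cc1Oc1c(Br)ccc(Br)c1O | target

Total step count: 8. Longest linear sequence: 7 steps (3 → 13, steps 2 to 8); step 1 is a one-step side branch that joins at step 4.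

Steps most likely to fail

Step 4. The carbenoid may be consumed by routes other than insertion into the phenol O–H: reaction with the enol hydroxyl of the product, attack on the solvent or on the ring A π-system, or Wolff rearrangement, all favoured if the hindered and rather electron-poor phenol adds slowly. Fallback: setting out from 6, the O–C1' bond would be made by Williamson alkylation and ring B closed afterwards by Claisen condensation. Purchased methyl 5-chloro-5-oxopentanoate is treated with Me3SiCHN2 (MeCN/THF, 0 °C) to give methyl 6-diazo-5-oxohexanoate F1, which HBr (48 % aq., Et2O, 0 °C) converts into methyl 6-bromo-5-oxohexanoate F2. Phenol 6 is alkylated with F2 (K2CO3, acetone, rt) to give methyl 6-(3,5-dibromo-2-methoxyphenoxy)-5-oxohexanoate F3. KOt-Bu (THF, 0 °C → rt) then closes the six-membered ring by intramolecular Claisen condensation of the aryloxy-substituted ketone enolate onto the ester, and the sequence returns to the route at 7.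

Step 6. The second bromination may stall, or proton and bromine transfer between enolates may scramble the halogen and bring in bromination at C4, so that the mixture aromatises to wrong substitution patterns. Fallback: setting out from 8, a single LiN(SiMe3)2/NBS cycle is run and monobromide 9 is isolated. Li2CO3/LiBr in DMF at 90 °C removes HBr and the resulting dienone tautomerises to 3-bromo-2-(3,5-dibromo-2-methoxyphenoxy)phenol F4. The missing C5' bromine is then introduced by amine-directed ortho-bromination of this phenol (NBS, i-Pr2NH (cat.), CH2Cl2, 0 °C), which should deliver bromine to the only free position ortho to the hydroxyl and not to the para position, returning to the route at 12.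

Step 3. Hydride migration may compete with aryl migration in the Criegee adduct, because the two bromines lower the migratory aptitude of the ring, which would divert material to the benzoic acid. Fallback: setting out from 3, oxidation and methylation are reversed. Dakin oxidation of the free salicylaldehyde (H2O2, NaOH, H2O, 0 °C → rt), in which the phenoxide drives aryl migration, gives 3,5-dibromobenzene-1,2-diol F5. Monomethylation with MeI and Li2CO3 (1 equiv) in DMF at 40 °C should then occur at the more acidic hydroxyl, the one ortho and para to the bromines, as in the selective 4-O-alkylation of 3,4-dihydroxybenzaldehyde, returning to the route at 6.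

Further compounds
F1 | step 4 | methyl 6-diazo-5-oxohexanoate | COC(=O)CCCC(=O)C=[N+]=[N-]
F2 | step 4 | methyl 6-bromo-5-oxohexanoate | COC(=O)CCCC(=O)CBr
F3 | step 4 | methyl 6-(3,5-dibromo-2-methoxyphenoxy)-5-oxohexanoate | COC(=O)CCCC(=O)COc1cc(Br)cc(Br)c1OC
F4 | step 6 | 3-bromo-2-(3,5-dibromo-2-methoxyphenoxy)phenol | COc1c(Br)cc(Br)cc1Oc1c(Br)cccc1O
F5 | step 3 | 3,5-dibromobenzene-1,2-diol | Oc1cc(Br)cc(Br)c1O
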